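Time was the question: the flask is read at 3.0 min, later than the last amber reading at 120 s, with twice the free monomer and the same initiator.

- amber: free monomer 1.5 M; initiator 60 mM; run made earlier
- flask: free monomer 3.0 M; initiator 60 mM; time 3.0 min

amber run (percent of the free monomer charged)

| time / s | monomer in chains / % | free monomer / % |
|---|---|---|
| 10.0 | 33.9 | 66.0 |
| 12.0 | 37.2 | 62.9 |
| 20.0 | 52.5 | 47.0 |
| 30.0 | 65.7 | 34.3 |
| 50.0 | 79.6 | 19.1 |
| 80.0 | 90.2 | 10.5 |
| 120 | 94.7 | 5.1 |

(scatter of a reading: 0.5 percentage points)

- what may be going on: free monomer + growing radical -> monomer in chains + growing radical; initiator -> 2 initiating radical; 2 growing radical -> dead chain; free monomer + initiating radical -> growing radical + monomer in chains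

- how much monomer in chains the flask holds at 3.0 min, in percent of the free monomer charged
- how much free monomer the flask holds at 3.0 min, in percent of the free monomer charged

In the amber run, free monomer and monomer in chains together stayed close to the whole charge, so I followed free monomer. The bench rule is a fixed half-life (pseudo-first-order), which makes the fraction left independent of the charge. The first amber reading gave a slope of 0.0416 s⁻¹, so a half-life of 16.7 s.

| amber time | free monomer read | fixed half-life gives |
|---|---|---|
| 20.0 s | 47.0 % | 43.5 % |
| 50.0 s | 19.1 % | 12.5 % |
| 120 s | 5.1 % | 0.679 % |

The late amber slope read 0.0189 s⁻¹, lower by a factor of 2.20. I took growing radical to follow the square root of a decaying initiator, so the slope falls exponentially at 0.009871 s⁻¹. The rule needs a time short against 101 s, and the flask's time is 1.78 of these, beyond that border.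

I therefore carried the reach, early slope over fall rate, the whole logarithmic drop of free monomer that this reckoning allows: 4.21. I assumed the flask's fraction left follows the amber curve at the doubled free monomer, since the initiator charge is the same, so I reckoned 83.1 % of the reach used by 3.0 min, leaving 3.03 % free monomer and 97.0 % in chains.

The forecast said 97 % in chains and 3 % free monomer, holding that doubling the monomer “leaves the fractional conversion unchanged”. The flask gave 95.7 % in chains and 4.35 % free monomer.

    free monomer + growing radical → monomer in chains + growing radical, rate k1*[growing radical]*[free monomer] (k = 28000 M⁻¹ s⁻¹)
    initiator → 2 initiating radical (k = 0.0240 s⁻¹)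
    2 growing radical → dead chain (k = 7.00 × 10⁸ M⁻¹ s⁻¹)
    free monomer + initiating radical → growing radical + monomer in chains (k = 3.90 × 10⁵ M⁻¹ s⁻¹)

At 0.285 min the flask's free monomer had a half-life of 0.35 min by the chain step, shorter than the 0.48 min of initiator by its own breakdown. At 3.00 min the flask kept 1.3 % of its initiator and 4.3 % of its free monomer. At 30.0 min the flask held 2.91 % free monomer, where the reach gives 1.48 %. For a neighbour flask charged with a quarter of the initiator, I scaled the reach by the square root to 2.10, which gives 17.5 % free monomer at the flask's time. That neighbour flask holds 22.3 % free monomer at 3.00 min.

(The numbers in the tables are calculated on assumed constants; noise was put on by code.)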